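All runs were computed with made-up constants, noise included.

One Sbt gives one Pdt, so the Sbt charge minus [Pdt] stayed the amount left to turn, whatever form it sat in.

| flask | Sbt | Ptn | Ctl | time |
|---|---|---|---|---|
| cedar | 0.250 M | 0.750 M | 0.0200 M |  |
| elm | 0.250 M | 0.750 M | 0.0600 M |  |
| oak | 0.250 M | 1.50 M | 0.0200 M |  |
| alder | 0.0830 M | 0.750 M | 0.0600 M | 66 min |

| cedar run: time / min | cedar run: [Pdt] / M | elm run: time / min | elm run: [Pdt] / M | oak run: time / min | oak run: [Pdt] / M |
|---|---|---|---|---|---|
| 2.6 | 0.0080 | 2.6 | 0.0208 | 2.6 | 0.0165 |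
| 4.5 | 0.0158 | 4.5 | 0.0377 | 4.5 | 0.0286 |
| 7.7 | 0.0229 | 7.7 | 0.0640 | 7.7 | 0.0499 |
| 13 | 0.0408 | 13 | 0.0939 | 13 | 0.0781 |
| 23 | 0.0654 | 23 | 0.1372 | 23 | 0.1204 |
| 39 | 0.0971 | 39 | 0.1771 | 39 | 0.1716 |
| 66 | 0.1330 | 66 | 0.2073 | 66 | 0.2161 |

(standard deviation of a reading: 0.002 M)

1. how the opening rate goes with [Ctl] round the charge of the cedar run: the exponent of the rate at two percent of Sbt gone to Pdt
2. how the opening rate goes with [Ptn] round the charge of the cedar run: the exponent of the rate at two percent of Sbt gone to Pdt
3. Pdt in the alder run at 66 min, as a share of the Sbt charged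

- Overall: Sbt + Ptn -> Pdt, with Ctl as catalyst.
- Constant volume, constant temperature.
- The analysis sees a species whether free or bound.
- "The second partner" is Ptn.
- An order is taken over about fifteen percent of the charge, up and down.

I read the order in Ctl by two ways. The first compared flasks at the same time. At 4.5 min, elm held 0.0377 M and cedar 0.0158 M, which gave an order of 0.792. The second compared them at nearly the same [Pdt]. Cedar held 0.0654 M at 23 min, and elm held 0.0640 M at 7.7 min. That gave an order of 0.996.

The two ways parted, and the first one cheated. At 4.5 min, elm had already made more Pdt than cedar, so that way compared two stages of conversion. The second way compared nearly the same [Pdt], so I trusted it.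

For Ptn, oak against cedar at 13 min gave a same-time order of 0.937. That way had read low for Ctl, so I took about one.

An order near one in Ctl let me count catalyst-minutes, the Ctl charge times the time. I called the halving dose the catalyst-minutes that bring [Pdt] to half of the Sbt charged. Between readings, elm gave 72.7 M·s and cedar gave 72.0 M·s.

Alder had the Ctl and Ptn charges of elm, with Sbt as the limiting reagent. Its Ctl charge times 66 min came to 238 M·s, which is 3.27 halving doses. I assumed that each dose halved what was left, and so I expected 89.6 %.

The forecast gave 0.9 for Ctl, 1.05 for Ptn and 89 % for alder, the last from “First-order plots in Sbt, corrected for Ptn”. It differed from my order of about one in Ctl and from my 89.6 %.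

The flask gave 0.99 for Ctl and 1.0 for Ptn round the cedar charge, and 93.7 % in alder.

    Ctl + Sbt ⇌ Ctl.Sbt, settled at all times (6.220 M⁻¹)
    Ctl.Sbt + Ptn → Pdt + Ctl + Lvg (0.5826 M⁻¹ min⁻¹)
    2 Sbt ⇌ Sbt2, settled at all times (6.320 M⁻¹)
    2 Ctl → 2 X (0.5814 M⁻¹ min⁻¹)

The simulated times to half conversion gave halving doses of 68.5 M·s for cedar and 71.3 M·s for elm, against my 72.0 M·s and 72.7 M·s. Alder's 93.7 % counted as 3.99 halvings, against my 3.27. Alder still stopped short of its Sbt charge, and the main reason was the loss of Ctl to X. The alder run gave 93.7 % with that step and 99.8 % without it, so the step accounted for 97 % of the missing Pdt.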